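The whole route rests on the C7–C8 bond, which is shared by the ten-membered carbocycle and the γ-lactone (locants below). In the target this bond is flanked by O8, O9 and the exocyclic C11=C13 methylene. That pattern is the retron of a Claisen rearrangement of an α-allyloxy enol ether. The precursor is therefore a 12-membered oxacycle. It consists of a geraniol-derived chain C6–C5–C4–C3–C2–C1–C10–C9 closed through O–C13H2–C11(CO2Me)=C7, with a formyl group (C8) on C9. Enol silylation and a [3,3] shift contract this ring by two atoms. The same operation forms C7–C8, sets C7 and C8, frees the C9 ketone and unveils the α-methylene ester. Reduction and lactonisation then finish the target.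

Key step: step 17

Locants (germacrane type, used throughout): ring C1–C10. C8 carries the lactone O, C9 the OH, C10 a CH3 (C14). C1–C3 are CH2. C4 (CH3 = C15) and C5 carry the epoxide, C6 the senecioate, and C7 carries C11(=C13H2)–C12(=O).
Assumption: C9, made in step 5, becomes sp2 in step 17, so it is carried as an epimer mixture and left undefined in the SMILES. The sense of induction in step 3 is taken from the geraniol-to-citronellol mnemonic, and the antipodal ligand would be used if it runs the other way.

Step 1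
Reactants: 1 geraniol
Product: 2 geranyl tert-butyldiphenylsilyl ether
Conditions: TBDPSCl, imidazole, CH2Cl2, 0 °C to rt
Reagents that add atoms: tert-butyl(chloro)diphenylsilane CC(C)(C)[Si](Cl)(c1ccccc1)c1ccccc1
Why: Imidazole-promoted silylation of the primary allylic alcohol (O6) gives a group that survives oxidation, hydrogenation, Grignard addition and NaH.

Step 2
Reactants: 2 geranyl tert-butyldiphenylsilyl ether
Product: 3 (2E,6E)-8-(tert-butyldiphenylsilyloxy)-2,6-dimethylocta-2,6-dien-1-ol
Conditions: SeO2 (cat.), t-BuOOH, salicylic acid (cat.), CH2Cl2, 0 °C to rt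
Reagents that add atoms: tert-butyl hydroperoxide CC(C)(C)OO
Why: Riley-type SeO2 allylic oxidation (ene reaction, then [2,3] shift) attacks the more electron-rich distal trisubstituted alkene at its E-methyl group, so C9 is oxygenated and the E geometry is kept.

Step 3
Reactants: 3 (2E,6E)-8-(tert-butyldiphenylsilyloxy)-2,6-dimethylocta-2,6-dien-1-ol
Product: 4 (2R,6E)-8-(tert-butyldiphenylsilyloxy)-2,6-dimethyloct-6-en-1-ol
Conditions: Ru(OAc)2[(R)-BINAP] (cat.), H2 (60 bar), MeOH, rt
Reagents that add atoms: none
Why: Noyori asymmetric hydrogenation needs the free allylic OH to bind ruthenium, so only C1=C10 is reduced and the ligand sets C10 as R while the silyl-protected C4=C5 alkene stays.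

Step 4
Reactants: 4 (2R,6E)-8-(tert-butyldiphenylsilyloxy)-2,6-dimethyloct-6-en-1-ol
Product: 5 (2R,6E)-8-(tert-butyldiphenylsilyloxy)-2,6-dimethyloct-6-enal
Conditions: Dess–Martin periodinane, CH2Cl2, 0 °C to rt
Reagents that add atoms: none
Why: Dess–Martin oxidation is fast and essentially neutral, so the α-stereocentre C10 should not epimerise.

Step 5
Reactants: 5 (2R,6E)-8-(tert-butyldiphenylsilyloxy)-2,6-dimethyloct-6-enal
Product: 6 (4R,8E)-10-(tert-butyldiphenylsilyloxy)-4,8-dimethyldeca-1,8-dien-3-ol (C9 epimers)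
Conditions: vinylMgBr, THF, −78 °C
Reagents that add atoms: vinylmagnesium bromide C=C[Mg]Br
Why: Grignard 1,2-addition brings in C8 as a masked formyl carbon, and the new carbinol centre C9 needs no control because step 17 makes it sp2.

Step 6
Reactants: 6 (4R,8E)-10-(tert-butyldiphenylsilyloxy)-4,8-dimethyldeca-1,8-dien-3-ol (C9 epimers)
Product: 7 O9-propargyl ether of 6
Conditions: NaH, propargyl bromide, Bu4NI (cat.), THF, 0 °C to rt
Reagents that add atoms: propargyl bromide C#CCBr
Why: Williamson ether synthesis with the reactive propargylic bromide installs the whole O–C13–C11≡C7 unit in one operation.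

Step 7
Reactants: 7 O9-propargyl ether of 6
Product: 8 (2E,7R)-3,7-dimethyl-8-(prop-2-yn-1-yloxy)deca-2,9-dien-1-ol (C9 epimers)
Conditions: TBAF, THF, 0 °C to rt
Reagents that add atoms: none
Why: Fluoride-induced desilylation frees O6–H, and no other group in 7 is fluoride-labile.

Step 8
Reactants: 8 (2E,7R)-3,7-dimethyl-8-(prop-2-yn-1-yloxy)deca-2,9-dien-1-ol (C9 epimers)
Product: 9 (2E,7R)-3,7-dimethyl-8-(prop-2-yn-1-yloxy)deca-2,9-dienal (C9 epimers)
Conditions: MnO2, CH2Cl2, rt
Reagents that add atoms: none
Why: MnO2 oxidises only the allylic alcohol and keeps the E geometry of C4=C5.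

Step 9
Reactants: 9 (2E,7R)-3,7-dimethyl-8-(prop-2-yn-1-yloxy)deca-2,9-dienal (C9 epimers)
Product: 10 (6E,11R)-12-ethenyl-7,11-dimethyl-1-oxacyclododec-6-en-3-yn-5-ol (C6 and C9 epimers)
Conditions: LiHMDS, THF (2 mM, slow addition of 9), −30 °C to rt
Reagents that add atoms: none
Why: Intramolecular acetylide addition to an enal without α-hydrogen closes the 12-membered ring at C6–C7 under high dilution, and the uncontrolled C6 centre is erased in step 10.

Step 10
Reactants: 10 (6E,11R)-12-ethenyl-7,11-dimethyl-1-oxacyclododec-6-en-3-yn-5-ol (C6 and C9 epimers)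
Product: 11 (6E,11R)-12-ethenyl-7,11-dimethyl-1-oxacyclododec-6-en-3-yn-5-one (C9 epimers)
Conditions: MnO2, CH2Cl2, rt
Reagents that add atoms: none
Why: MnO2 oxidation of the doubly activated (allylic and propargylic) carbinol converges both C6 epimers on one cross-conjugated ynone.

Step 11
Reactants: 11 (6E,11R)-12-ethenyl-7,11-dimethyl-1-oxacyclododec-6-en-3-yn-5-one (C9 epimers)
Product: 12 (5R,6E,11R)-12-ethenyl-7,11-dimethyl-1-oxacyclododec-6-en-3-yn-5-ol (C9 epimers)
Conditions: (R)-Me-CBS (cat.), catecholborane, toluene, −78 °C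
Reagents that add atoms: none
Why: Corey–Bakshi–Shibata reduction tells the large β,β-disubstituted alkenyl residue from the slim alkynyl residue, so the (R)-catalyst should set C6 as drawn, and catecholborane at low temperature avoids hydroboration.

Step 12
Reactants: 12 (5R,6E,11R)-12-ethenyl-7,11-dimethyl-1-oxacyclododec-6-en-3-yn-5-ol (C9 epimers)
Product: 14 (3Z,5R,6E,11R)-12-ethenyl-3-iodo-7,11-dimethyl-1-oxacyclododeca-3,6-dien-5-ol (C9 epimers), via alkenylalanate 13 (not isolated)
Conditions: Red-Al, THF, −20 to 0 °C; then I2, −78 °C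
Reagents that add atoms: iodine II; Red-Al [Na+].[AlH2-](OCCOC)OCCOC (its Na, Al and alkoxide ligands stay only in 13)
Why: Hydroxyl-directed trans-hydroalumination of the propargylic alcohol places Al on the distal carbon C11 in a five-membered alanate, iodinolysis with retention puts iodine cis to C6, and the low temperature suppresses β-alkoxide loss to an allene.

Step 13
Reactants: 14 (3Z,5R,6E,11R)-12-ethenyl-3-iodo-7,11-dimethyl-1-oxacyclododeca-3,6-dien-5-ol (C9 epimers)
Product: 15 macrocyclic 4,5-epoxy-6-ol (4R,5R,6S,10R; C11 iodide; C9 epimers)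
Conditions: mCPBA, CH2Cl2, 0 °C
Reagents that add atoms: 3-chloroperbenzoic acid O=C(OO)c1cccc(Cl)c1
Why: In this Henbest-type directed epoxidation A1,3 strain with C15 holds H6 in the alkene plane, so O6–H sits on the outer face of the macrocycle and guides the peracid there (threo) to set 4R,5R, while the iodoalkene and the vinyl group are too electron-poor to compete.

Step 14
Reactants: 15 macrocyclic 4,5-epoxy-6-ol (4R,5R,6S,10R; C11 iodide; C9 epimers)
Product: 16 macrocyclic 6-senecioate (4R,5R,6R,10R; C11 iodide; C9 epimers)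
Conditions: 3-methylbut-2-enoic acid, PPh3, DIAD, toluene, 0 °C to rt
Reagents that add atoms: 3-methylbut-2-enoic acid CC(C)=CC(=O)O
Why: Mitsunobu esterification installs the senecioate with SN2 inversion at C6 and so turns the threo epoxy alcohol into the erythro epoxy ester (6R) of the target.

Step 15
Reactants: 16 macrocyclic 6-senecioate (4R,5R,6R,10R; C11 iodide; C9 epimers)
Product: 17 macrocyclic methyl (Z)-enoate (CO2Me on C11 cis to C6; C9 epimers)
Conditions: PdCl2(PPh3)2 (cat.), CO (1 atm), Et3N, MeOH–THF, 40 °C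
Reagents that add atoms: carbon monoxide [C-]#[O+]; methanol CO
Why: Pd-catalysed methoxycarbonylation of the alkenyl iodide keeps the alkene geometry, because oxidative addition into C–I is much faster than ionisation of the allylic ester, and it brings in C12.

Step 16
Reactants: 17 macrocyclic methyl (Z)-enoate (CO2Me on C11 cis to C6; C9 epimers)
Product: 19 macrocyclic α-alkoxy aldehyde (C8 formyl on C9; C9 epimers), via diol 18 (not isolated)
Conditions: OsO4 (cat.), NaIO4, 2,6-lutidine, dioxane–H2O, rt
Reagents that add atoms: sodium periodate [Na+].[O-]I(=O)(=O)=O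
Why: Lemieux–Johnson cleavage picks the only unconjugated monosubstituted alkene, since both enoates are trisubstituted and electron-poor.

Step 17
Reactants: 19 macrocyclic α-alkoxy aldehyde (C8 formyl on C9; C9 epimers)
Product: 22 ten-membered α-hydroxy ketone (4R,5R,6R,7S,8S,10R), via Z-enol silane 20 (not isolated), via silyloxy ketone 21 (not isolated)
Conditions: LiHMDS (1.0 equiv), TMSCl, THF, −78 °C; toluene, 100 °C; then TBAF/AcOH, THF, 0 °C
Reagents that add atoms: chlorotrimethylsilane C[Si](C)(C)Cl (silicon stays only in 20 and 21)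
Why: Lithium-chelated deprotonation of the α-alkoxy aldehyde (Li bridging O8 and the ring oxygen) and O-silylation give the (Z)-enol silane 20, an allyl vinyl ether C8=C9–O–C13–C11=C7 whose vinyl terminus C8 is exocyclic and whose allyl part is endocyclic, so that the concerted suprafacial [3,3] shift makes C7–C8, breaks O–C13 and replaces the ring segment O–C13–C11 by C8 (12 to 10 ring atoms). The closest known reaction types are the aliphatic Claisen rearrangement of α-allyloxy enol derivatives (siloxy and anionic oxy-Claisen variants) and macrocyclic Claisen ring contractions, and here the donor on C8 and the acceptor ester on C11 polarise and accelerate the shift. Only the ten-membered carbocycle is closed, by sigmatropic C–C bond formation through a six-centre chair, the boat being disfavoured because it eclipses C10 on C9 with the ester on C11. In the chair the Z enol silane (O8 pseudoaxial) and the C7=C11 geometry with C6 trans to C13 (C6 pseudoequatorial) translate into the anti O8/C6 relationship, so C8 (S) is controlled by the two alkene geometries relative to C7. C7 (S) is controlled by C6, because A1,3 strain with the cis ester holds H6 in the alkene plane, the ring can loop only over the face that carries C5 and leaves the senecioate outside, and C8 therefore bonds anti to the C6–O bond. The step needs aldehyde α-deprotonation in preference to vinylogous deprotonation of the enoates (secured by the large pKa gap, one equivalent of base and −78 °C) and a pure Z enol silane (secured by chelation and by the bulk of C10), and buffered fluoride finally frees O8–H without opening the epoxide.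

Step 18
Reactants: 22 ten-membered α-hydroxy ketone (4R,5R,6R,7S,8S,10R)
Product: 24 target CNP0119422.1, via dihydroxy ester 23 (not isolated)
Conditions: Zn(BH4)2, Et2O, −30 °C to rt; aqueous work-up, then SiO2, CH2Cl2, rt
Reagents that add atoms: none
Why: In this chelation-controlled (Cram-chelate) reduction zinc bridges O8 and O9, hydride arrives from the outer face opposite C7 and sets 9R (8,9-anti), and O8 then closes the trans γ-lactone by 5-exo-trig transesterification of the neighbouring acrylate in preference to the six-membered alternative through O9.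

Compound list
1 | geraniol, (2E)-3,7-dimethylocta-2,6-dien-1-ol | CC(C)=CCC/C(C)=C/CO | starting material
2 | geranyl tert-butyldiphenylsilyl ether | CC(C)=CCC/C(C)=C/CO[Si](c1ccccc1)(c1ccccc1)C(C)(C)C | intermediate
3 | (2E,6E)-8-(tert-butyldiphenylsilyloxy)-2,6-dimethylocta-2,6-dien-1-ol | OC/C(C)=C/CC/C(C)=C/CO[Si](c1ccccc1)(c1ccccc1)C(C)(C)C | intermediate
4 | (2R,6E)-8-(tert-butyldiphenylsilyloxy)-2,6-dimethyloct-6-en-1-ol | OC[C@H](C)CCC/C(C)=C/CO[Si](c1ccccc1)(c1ccccc1)C(C)(C)C | intermediate
5 | (2R,6E)-8-(tert-butyldiphenylsilyloxy)-2,6-dimethyloct-6-enal | O=C[C@H](C)CCC/C(C)=C/CO[Si](c1ccccc1)(c1ccccc1)C(C)(C)C | intermediate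
6 | (4R,8E)-10-(tert-butyldiphenylsilyloxy)-4,8-dimethyldeca-1,8-dien-3-ol, C9 epimers | C=CC(O)[C@H](C)CCC/C(C)=C/CO[Si](c1ccccc1)(c1ccccc1)C(C)(C)C | intermediate
7 | O9-propargyl ether of 6, C9 epimers | C=CC(OCC#C)[C@H](C)CCC/C(C)=C/CO[Si](c1ccccc1)(c1ccccc1)C(C)(C)C | intermediate
8 | (2E,7R)-3,7-dimethyl-8-(prop-2-yn-1-yloxy)deca-2,9-dien-1-ol, C9 epimers | C=CC(OCC#C)[C@H](C)CCC/C(C)=C/CO | intermediate
9 | (2E,7R)-3,7-dimethyl-8-(prop-2-yn-1-yloxy)deca-2,9-dienal, C9 epimers | C=CC(OCC#C)[C@H](C)CCC/C(C)=C/C=O | intermediate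
10 | (6E,11R)-12-ethenyl-7,11-dimethyl-1-oxacyclododec-6-en-3-yn-5-ol, C6 and C9 epimers | C=CC1OCC#CC(O)/C=C(C)/CCC[C@H]1C | intermediate
11 | (6E,11R)-12-ethenyl-7,11-dimethyl-1-oxacyclododec-6-en-3-yn-5-one, C9 epimers | C=CC1OCC#CC(=O)/C=C(C)/CCC[C@H]1C | intermediate
12 | (5R,6E,11R)-12-ethenyl-7,11-dimethyl-1-oxacyclododec-6-en-3-yn-5-ol, C9 epimers | C=CC1OCC#C[C@H](O)/C=C(C)/CCC[C@H]1C | intermediate
13 | sodium alkenylalanate, five-membered O6–Al–C11 ring, two 2-methoxyethoxide ligands | C=CC1OCC2=C[C@H](O[Al-]2(OCCOC)OCCOC)/C=C(C)/CCC[C@H]1C.[Na+] | intermediate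
14 | (3Z,5R,6E,11R)-12-ethenyl-3-iodo-7,11-dimethyl-1-oxacyclododeca-3,6-dien-5-ol, C9 epimers | C=CC1OC/C(I)=C/[C@H](O)/C=C(C)/CCC[C@H]1C | intermediate
15 | macrocyclic 4,5-epoxy-6-ol, (4R,5R,6S,10R), iodine on C11 cis to C6, C9 epimers | C=CC1OC/C(I)=C/[C@H](O)[C@H]2O[C@]2(C)CCC[C@H]1C | intermediate
16 | macrocyclic 6-senecioate, (4R,5R,6R,10R), iodine on C11 cis to C6, C9 epimers | C=CC1OC/C(I)=C/[C@@H](OC(=O)C=C(C)C)[C@H]2O[C@]2(C)CCC[C@H]1C | intermediate
17 | macrocyclic methyl (Z)-enoate, CO2Me on C11 cis to C6, vinyl on C9, C9 epimers | C=CC1OC/C(C(=O)OC)=C/[C@@H](OC(=O)C=C(C)C)[C@H]2O[C@]2(C)CCC[C@H]1C | intermediate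
18 | 1,2-diol from the vinyl group of 17 | OCC(O)C1OC/C(C(=O)OC)=C/[C@@H](OC(=O)C=C(C)C)[C@H]2O[C@]2(C)CCC[C@H]1C | intermediate
19 | macrocyclic α-alkoxy aldehyde, formyl C8 on C9, C9 epimers | O=CC1OC/C(C(=O)OC)=C/[C@@H](OC(=O)C=C(C)C)[C@H]2O[C@]2(C)CCC[C@H]1C | intermediate
20 | (Z)-trimethylsilyl enol ether of 19, exocyclic C8=C9, OSiMe3 cis to the ring oxygen | C[Si](C)(C)O/C=C1\OC/C(C(=O)OC)=C/[C@@H](OC(=O)C=C(C)C)[C@H]2O[C@]2(C)CCC[C@H]1C | intermediate
21 | ten-membered 8-trimethylsilyloxy 9-ketone with the C7 acrylate side chain | C=C(C(=O)OC)[C@H]1[C@H](O[Si](C)(C)C)C(=O)[C@H](C)CCC[C@@]2(C)O[C@@H]2[C@@H]1OC(=O)C=C(C)C | intermediate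
22 | ten-membered 8-hydroxy 9-ketone, (4R,5R,6R,7S,8S,10R) | C=C(C(=O)OC)[C@H]1[C@H](O)C(=O)[C@H](C)CCC[C@@]2(C)O[C@@H]2[C@@H]1OC(=O)C=C(C)C | intermediate
23 | ten-membered 8,9-dihydroxy methyl ester, (4R,5R,6R,7S,8S,9R,10R) | C=C(C(=O)OC)[C@H]1[C@H](O)[C@H](O)[C@H](C)CCC[C@@]2(C)O[C@@H]2[C@@H]1OC(=O)C=C(C)C | intermediate
24 | CNP0119422.1, (4R,5R,6R,7S,8S,9R,10R) | C=C1C(=O)O[C@@H]2[C@H](O)[C@H](C)CCC[C@@]3(C)O[C@@H]3[C@H](OC(=O)C=C(C)C)[C@@H]12 | target

Total step count: 18. Longest linear sequence: 18 steps, from geraniol.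

Steps most likely to fail

Step 17 (key step).
- What may go wrong: erosion of the enol silane geometry, or leakage through a boat, would scramble C8. The base could deprotonate the Z-enoate in a vinylogous sense. The rearrangement could also be too slow, so that thermal decomposition takes over.
- Fallback, from 16 back to the route at 24: the ester is taken out of the rearranging array and the lactone is built last.
- Lemieux–Johnson cleavage of 16 runs through the iodo diol F1 to the iodo aldehyde F2.
- Enol silylation gives the iodo enol silane F3, and the Claisen contraction gives the iodoallyl silyloxy ketone F4. Buffered fluoride then frees the iodoallyl hydroxy ketone F5.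
- Zn(BH4)2 reduction under chelation control gives the iodoallyl diol F6.
- Pd-catalysed carbonylative lactonisation (Pd(PPh3)4, CO, Et3N, THF, 50 °C) closes the α-methylene-γ-lactone through O8 and delivers 24.

Step 14.
- What may go wrong: the SN2 displacement at C6 inside the macrocycle may be slow. Elimination, allylic transposition, or partial retention through participation of the epoxide could then compete.
- Fallback, from 15 back to the route at 16: inversion by redox instead of substitution.
- Dess–Martin oxidation gives the epoxy enone F7.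
- Zn(BH4)2 reduction, which on α,β-epoxy ketones favours the erythro epoxy alcohol, gives the 6-epi alcohol F8.
- Acylation with senecioic anhydride and DMAP then gives 16.

Step 9.
- What may go wrong: oligomerisation may outrun ring closure, and γ-deprotonation of the enal may compete with acetylide formation.
- Fallback, from 9 back to the route at 10: the basic acetylide is replaced by a chromium alkynyl.
- NIS with catalytic AgNO3 in acetone converts 9 into the iodoalkyne F9.
- A Nozaki–Hiyama–Kishi macrocyclisation (CrCl2, NiCl2 cat., THF–DMF, high dilution) closes the ring to 10 under non-basic conditions.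

Further compounds
F1 | step 17 | iodo diol, 1,2-diol from the vinyl group of 16 | OCC(O)C1OC/C(I)=C/[C@@H](OC(=O)C=C(C)C)[C@H]2O[C@]2(C)CCC[C@H]1C
F2 | step 17 | iodo aldehyde, formyl C8 on C9, iodine on C11 | O=CC1OC/C(I)=C/[C@@H](OC(=O)C=C(C)C)[C@H]2O[C@]2(C)CCC[C@H]1C
F3 | step 17 | iodo enol silane, (Z)-trimethylsilyl enol ether of F2 | C[Si](C)(C)O/C=C1\OC/C(I)=C/[C@@H](OC(=O)C=C(C)C)[C@H]2O[C@]2(C)CCC[C@H]1C
F4 | step 17 | iodoallyl silyloxy ketone, ten-membered ring | C=C(I)[C@H]1[C@H](O[Si](C)(C)C)C(=O)[C@H](C)CCC[C@@]2(C)O[C@@H]2[C@@H]1OC(=O)C=C(C)C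
F5 | step 17 | iodoallyl hydroxy ketone, ten-membered ring | C=C(I)[C@H]1[C@H](O)C(=O)[C@H](C)CCC[C@@]2(C)O[C@@H]2[C@@H]1OC(=O)C=C(C)C
F6 | step 17 | iodoallyl diol, ten-membered ring, 8,9-anti | C=C(I)[C@H]1[C@H](O)[C@H](O)[C@H](C)CCC[C@@]2(C)O[C@@H]2[C@@H]1OC(=O)C=C(C)C
F7 | step 14 | epoxy enone, C6 ketone of 15 | C=CC1OC/C(I)=C/C(=O)[C@H]2O[C@]2(C)CCC[C@H]1C
F8 | step 14 | 6-epi alcohol, erythro epoxy alcohol (4R,5R,6R,10R) | C=CC1OC/C(I)=C/[C@@H](O)[C@H]2O[C@]2(C)CCC[C@H]1C
F9 | step 9 | iodoalkyne of 9 | C=CC(OCC#CI)[C@H](C)CCC/C(C)=C/C=O
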